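**Plan**
- Retrosynthetic cuts, in order: C2–Cl and C3–Br (back to the C2=C3 alkene through its epoxide), C10–Br (back to the C10 alcohol of opposite configuration), C3–CH3 (enol triflate, before it the C3 ketone), C6–C7 (ring A), then C9–C10 and the two C11–CH3 bonds of the side chain.
- Enabling feature: ring B (C6, C1–C5) is a para-substituted phenol in reduced form, with C3 para to the spiro carbon C6, and ring A carries its C7(Me)=C8 double bond directly on C6. The C6–C7 bond is therefore the ipso attack of a phenol on a methyl-capped alkyne.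
- Forward: (4-hydroxyphenyl)acetonitrile is dimethylated and reduced to the aldehyde, the three-carbon alkyne unit is added, and ring A is closed onto the phenol, which becomes ring B. Ring B is then reduced one arm at a time, methylated, and halogenated last.
- Stereochemistry: C10 comes from a catalyst-controlled allenylboration (S) and is inverted to R in the Appel step. C6 comes from a catalyst-controlled desymmetrising conjugate reduction. C2 and C3 come from a face-selective epoxidation, invertive opening at C3, and retentive substitution at C2 through a bromonium ion.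

Key step: step 8

Remark on numbering (used in all names): C6 is the spiro carbon; ring A is C6–C7(Me)=C8–C9–C10–C11(Me)2; ring B is C6–C1–C2–C3–C4–C5. This is not the von Baeyer numbering.

Assumption: in diene 22 and its epoxide, ring B holds C7 pseudo-axial and the bulkier quaternary C11 pseudo-equatorial at C6, so that the face of C2=C3 syn to C11 is the open one.

**Route**

Step 1
Reactants: 1 2-(4-hydroxyphenyl)acetonitrile
Product: 2 2-[4-(tert-butyldimethylsilyloxy)phenyl]acetonitrile
Conditions: TBSCl, imidazole, DMF, 25 °C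
Reagents that add atoms: tert-butyldimethylsilyl chloride, CC(C)(C)[Si](C)(C)Cl
Why: Imidazole-assisted silylation masks the acidic phenol so that only the benzylic CH2 is deprotonated in the next step.

Step 2
Reactants: 2 2-[4-(tert-butyldimethylsilyloxy)phenyl]acetonitrile
Product: 4 2-[4-(tert-butyldimethylsilyloxy)phenyl]-2-methylpropanenitrile, via monomethyl nitrile 3 (not isolated)
Conditions: NaHMDS (1.1 equiv), MeI, THF, −78 °C; second portion NaHMDS (1.2 equiv), MeI, −78 → 0 °C
Reagents that add atoms: iodomethane, CI
Why: Two cycles of deprotonation and SN2 methylation of the benzylic nitrile anion (exhaustive α-alkylation) build the quaternary C11 with both methyl groups, and the reaction stops once no α-hydrogen is left.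

Step 3
Reactants: 4 2-[4-(tert-butyldimethylsilyloxy)phenyl]-2-methylpropanenitrile
Product: 6 2-[4-(tert-butyldimethylsilyloxy)phenyl]-2-methylpropanal, via N-aluminio aldimine 5 (not isolated)
Conditions: DIBAL-H, toluene, −78 → 0 °C; then 1 M HCl, 0 °C
Reagents that add atoms: water, O
Why: DIBAL-H adds once to the nitrile and the N-aluminio imine resists further hydride, so hydrolysis should give the non-enolisable neopentyl aldehyde without over-reduction (nitrile half-reduction).

Step 4
Reactants: 6 2-[4-(tert-butyldimethylsilyloxy)phenyl]-2-methylpropanal and 7 allenylboronic acid pinacol ester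
Product: 9 (3S)-2-[4-(tert-butyldimethylsilyloxy)phenyl]-2-methylhex-5-yn-3-ol, via pinacol borate ester 8 (not isolated)
Conditions: (S)-TRIP (5 mol%), 4 Å MS, toluene, 0 → 25 °C; aq. NaHCO3
Reagents that add atoms: none
Why: Chiral phosphoric acid-catalysed allenylboration (SE2′ addition through a closed six-membered transition state, the catalyst binding the boronate oxygen and the formyl hydrogen) gives the homopropargylic alcohol and sets C10 as S by catalyst control of the aldehyde face; the sense is to be confirmed on the Mosher esters, with the antipodal catalyst as the remedy.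

Step 5
Reactants: 9 (3S)-2-[4-(tert-butyldimethylsilyloxy)phenyl]-2-methylhex-5-yn-3-ol
Product: 10 tert-butyl{4-[(3S)-3-(tert-butyldimethylsilyloxy)-2-methylhex-5-yn-2-yl]phenoxy}dimethylsilane
Conditions: TBSOTf, 2,6-lutidine, CH2Cl2, 0 °C
Reagents that add atoms: tert-butyldimethylsilyl trifluoromethanesulfonate, CC(C)(C)[Si](C)(C)OS(=O)(=O)C(F)(F)F
Why: A silyl triflate with a hindered pyridine base silylates even this neopentyl secondary alcohol, which must be masked so that it cannot add to the gold-activated alkyne or, later, to the dienone.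

Step 6
Reactants: 10 tert-butyl{4-[(3S)-3-(tert-butyldimethylsilyloxy)-2-methylhex-5-yn-2-yl]phenoxy}dimethylsilane
Product: 12 tert-butyl{4-[(3S)-3-(tert-butyldimethylsilyloxy)-2-methylhept-5-yn-2-yl]phenoxy}dimethylsilane, via lithium acetylide 11 (not isolated)
Conditions: n-BuLi (1.05 equiv), THF, −78 °C; MeI, −78 → 25 °C
Reagents that add atoms: iodomethane, CI
Why: Deprotonation of the terminal alkyne and SN2 methylation of the lithium acetylide installs the future C7 methyl group without touching either silyl ether.

Step 7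
Reactants: 12 tert-butyl{4-[(3S)-3-(tert-butyldimethylsilyloxy)-2-methylhept-5-yn-2-yl]phenoxy}dimethylsilane
Product: 13 4-[(3S)-3-(tert-butyldimethylsilyloxy)-2-methylhept-5-yn-2-yl]phenol
Conditions: K2CO3 (0.5 equiv), MeOH, 25 °C
Reagents that add atoms: none
Why: Base-mediated methanolysis cleaves the aryl silyl ether (phenoxide is the far better leaving group) and leaves the hindered secondary alkyl silyl ether, freeing the para-hydroxyl that drives the ipso attack.

Step 8
Reactants: 13 4-[(3S)-3-(tert-butyldimethylsilyloxy)-2-methylhept-5-yn-2-yl]phenol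
Product: 14 (10S)-10-(tert-butyldimethylsilyloxy)-7,11,11-trimethylspiro[5.5]undeca-1,4,7-trien-3-one
Conditions: [JohnPhosAu(MeCN)]SbF6 (5 mol%), CH2Cl2, 25 °C
Reagents that add atoms: none
Why: Cationic gold(I) binds the C7≡C8 triple bond and the para carbon of the phenol (C6) attacks it anti to gold at C7, giving a vinylgold oxocarbenium ion that loses the phenolic proton and is then protodeaurated at C8 by that same proton. The closest known reaction type is the gold(I)-catalysed (or iodonium-induced) dearomative ipso-cyclisation of para-alkynyl-tethered phenols and anisoles to spirocyclohexadienones. Ring A closes in the 6-endo-dig mode, both alkyne carbons ending in the ring as the C7(Me)=C8 alkene. No stereocentre is formed, because C6 still carries two identical dienone arms, and C10 is carried through unchanged. The step needs ipso rather than ortho attack, which the para-hydroxyl secures (the ortho carbons are meta to it), and endo rather than 5-exo closure, for which the substrate offers the less hindered methyl-bearing alkyne terminus and the C11 gem-dimethyl group (Thorpe–Ingold) and the catalyst a bulky biaryl phosphine of the kind that favours endo carbocyclisation. The quaternary C11 leaves no benzylic hydrogen for rearomatisation, and the encumbered silyl ether oxygen is a poor competitor for the alkyne.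

Step 9
Reactants: 14 (10S)-10-(tert-butyldimethylsilyloxy)-7,11,11-trimethylspiro[5.5]undeca-1,4,7-trien-3-one
Product: 16 (6S,10S)-10-(tert-butyldimethylsilyloxy)-7,11,11-trimethylspiro[5.5]undeca-1,7-dien-3-one, via silyl dienol ether 15 (not isolated)
Conditions: [Rh(Phebox-iPr)(OAc)2(H2O)] (2 mol%, the antipode that reduces C4=C5), (EtO)2MeSiH, toluene, 50 °C; then 1 M HCl, THF, 0 °C
Reagents that add atoms: none
Why: Rhodium–Phebox-catalysed asymmetric conjugate hydrosilylation, a known way to desymmetrise 4,4-disubstituted cyclohexadienones, should deliver hydride to C5 of the enone arm cis to the C10 oxygen only (the silyl dienol ether cannot be reduced again), which makes C6 stereogenic as S under catalyst control; the two possible products are diastereomers because of C10 and can be separated.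

Step 10
Reactants: 16 (6S,10S)-10-(tert-butyldimethylsilyloxy)-7,11,11-trimethylspiro[5.5]undeca-1,7-dien-3-one
Product: 18 (6S,10S)-10-(tert-butyldimethylsilyloxy)-7,11,11-trimethylspiro[5.5]undeca-2,7-dien-3-yl trifluoromethanesulfonate, via lithium enolate 17 (not isolated)
Conditions: Li, NH3(l)/THF, t-BuOH (1 equiv), −78 °C; isoprene; NH3 off; PhNTf2, THF, 0 → 25 °C
Reagents that add atoms: N-phenylbis(trifluoromethanesulfonimide), O=S(=O)(N(c1ccccc1)S(=O)(=O)C(F)(F)F)C(F)(F)F
Why: Dissolving-metal conjugate reduction of the enone, which is insensitive to the crowding at C1, gives the regiodefined C2=C3 lithium enolate, and this is trapped on oxygen with the triflimide (reductive enol triflate formation) without touching C6 or C10.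

Step 11
Reactants: 18 (6S,10S)-10-(tert-butyldimethylsilyloxy)-7,11,11-trimethylspiro[5.5]undeca-2,7-dien-3-yl trifluoromethanesulfonate
Product: 19 tert-butyldimethyl{[(6S,10S)-3,7,11,11-tetramethylspiro[5.5]undeca-2,7-dien-10-yl]oxy}silane
Conditions: MeMgBr, Fe(acac)3 (5 mol%), THF/NMP, −30 → 0 °C
Reagents that add atoms: methylmagnesium bromide, C[Mg]Br
Why: Iron-catalysed Kumada-type cross-coupling of the enol triflate with the methyl Grignard reagent replaces triflate by the C3 methyl group at low temperature and tolerates the silyl ether.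

Step 12
Reactants: 19 tert-butyldimethyl{[(6S,10S)-3,7,11,11-tetramethylspiro[5.5]undeca-2,7-dien-10-yl]oxy}silane
Product: 20 (6S,10S)-3,7,11,11-tetramethylspiro[5.5]undeca-2,7-dien-10-ol
Conditions: HF·pyridine, THF/pyridine, 0 → 25 °C
Reagents that add atoms: none
Why: Fluoride-driven Si–O cleavage under buffered conditions should leave both trisubstituted alkenes alone, and no enone remains to which the freed alcohol could add.

Step 13
Reactants: 20 (6S,10S)-3,7,11,11-tetramethylspiro[5.5]undeca-2,7-dien-10-ol
Product: 22 (6S,10R)-10-bromo-3,7,11,11-tetramethylspiro[5.5]undeca-2,7-diene, via alkoxyphosphonium bromide 21 (not isolated)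
Conditions: CBr4, (n-Oct)3P, pyridine, toluene, 70 °C
Reagents that add atoms: tetrabromomethane, BrC(Br)(Br)Br
Why: Appel bromination, in which bromide displaces the alkoxyphosphonium group from the rear (SN2), inverts C10 from S to R; the neutral, non-ionising medium is meant to hold back methyl migration and elimination at this neopentyl centre.

Step 14
Reactants: 22 (6S,10R)-10-bromo-3,7,11,11-tetramethylspiro[5.5]undeca-2,7-diene
Product: 23 (2S,3R,6S,10R)-10-bromo-2,3-epoxy-3,7,11,11-tetramethylspiro[5.5]undec-7-ene
Conditions: mCPBA (1.0 equiv), NaHCO3, CH2Cl2, −20 → 0 °C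
Reagents that add atoms: 3-chloroperoxybenzoic acid, OOC(=O)c1cccc(Cl)c1
Why: Prilezhaev epoxidation should go to C2=C3, which is more accessible and more electron-rich than C7=C8 (flanked by the spiro carbon and deactivated by the homoallylic bromine), and from the face syn to C11 because the axial C7 with its methyl group covers the other face; this sets C2 (S) and the oxygen face at C3.

Step 15
Reactants: 23 (2S,3R,6S,10R)-10-bromo-2,3-epoxy-3,7,11,11-tetramethylspiro[5.5]undec-7-ene
Product: 24 (2S,3S,6S,10R)-3,10-dibromo-3,7,11,11-tetramethylspiro[5.5]undec-7-en-2-ol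
Conditions: 48% aq. HBr (1.1 equiv), Et2O, −20 → 0 °C
Reagents that add atoms: hydrogen bromide, Br
Why: Acid-mediated Markovnikov opening of the trisubstituted epoxide, in which bromide attacks the tertiary C3 anti to the protonated oxygen (borderline SN2, inversion), gives 3S with the methyl group syn to C11, while the diaxial path to C2 is blocked by the axial C7.

Step 16
Reactants: 24 (2S,3S,6S,10R)-3,10-dibromo-3,7,11,11-tetramethylspiro[5.5]undec-7-en-2-ol
Product: 27 (2S,3S,6S,10R)-3,10-dibromo-2-chloro-3,7,11,11-tetramethylspiro[5.5]undec-7-ene, via imidate salt 25 (not isolated), via bromonium chloride 26 (not isolated)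
Conditions: 1-chloro-N,N,2-trimethylprop-1-en-1-amine (1.5 equiv), CH2Cl2, 0 → 40 °C
Reagents that add atoms: 1-chloro-N,N,2-trimethylprop-1-en-1-amine, CC(C)=C(Cl)N(C)C
Why: Chlorodehydroxylation with neighbouring-bromine participation (Winstein-type double inversion): the trans C3 bromine expels the activated C2 oxygen to give the bromonium ion on the C7 face and chloride reopens it at C2 from the C11 face, so C2 keeps its configuration; the alternative tertiary chloride is the strained diaxial isomer, which can return through the same ion.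

**Compound list**
1 | 2-(4-hydroxyphenyl)acetonitrile | N#CCc1ccc(O)cc1 | starting material
2 | 2-[4-(tert-butyldimethylsilyloxy)phenyl]acetonitrile | N#CCc1ccc(O[Si](C)(C)C(C)(C)C)cc1 | intermediate
3 | 2-[4-(tert-butyldimethylsilyloxy)phenyl]propanenitrile (racemic, not isolated) | CC(C#N)c1ccc(O[Si](C)(C)C(C)(C)C)cc1 | intermediate
4 | 2-[4-(tert-butyldimethylsilyloxy)phenyl]-2-methylpropanenitrile | CC(C)(C#N)c1ccc(O[Si](C)(C)C(C)(C)C)cc1 | intermediate
5 | N-(diisobutylaluminio)aldimine of 6 (not isolated) | CC(C)C[Al](CC(C)C)N=CC(C)(C)c1ccc(O[Si](C)(C)C(C)(C)C)cc1 | intermediate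
6 | 2-[4-(tert-butyldimethylsilyloxy)phenyl]-2-methylpropanal | CC(C)(C=O)c1ccc(O[Si](C)(C)C(C)(C)C)cc1 | intermediate
7 | allenylboronic acid pinacol ester | C=C=CB1OC(C)(C)C(C)(C)O1 | starting material
8 | pinacol borate ester of alcohol 9 (not isolated) | C#CC[C@H](OB1OC(C)(C)C(C)(C)O1)C(C)(C)c1ccc(O[Si](C)(C)C(C)(C)C)cc1 | intermediate
9 | (3S)-2-[4-(tert-butyldimethylsilyloxy)phenyl]-2-methylhex-5-yn-3-ol | C#CC[C@H](O)C(C)(C)c1ccc(O[Si](C)(C)C(C)(C)C)cc1 | intermediate
10 | tert-butyl{4-[(3S)-3-(tert-butyldimethylsilyloxy)-2-methylhex-5-yn-2-yl]phenoxy}dimethylsilane | C#CC[C@H](O[Si](C)(C)C(C)(C)C)C(C)(C)c1ccc(O[Si](C)(C)C(C)(C)C)cc1 | intermediate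
11 | lithium acetylide of 10 (not isolated) | [Li]C#CC[C@H](O[Si](C)(C)C(C)(C)C)C(C)(C)c1ccc(O[Si](C)(C)C(C)(C)C)cc1 | intermediate
12 | tert-butyl{4-[(3S)-3-(tert-butyldimethylsilyloxy)-2-methylhept-5-yn-2-yl]phenoxy}dimethylsilane | CC#CC[C@H](O[Si](C)(C)C(C)(C)C)C(C)(C)c1ccc(O[Si](C)(C)C(C)(C)C)cc1 | intermediate
13 | 4-[(3S)-3-(tert-butyldimethylsilyloxy)-2-methylhept-5-yn-2-yl]phenol | CC#CC[C@H](O[Si](C)(C)C(C)(C)C)C(C)(C)c1ccc(O)cc1 | intermediate
14 | (10S)-10-(tert-butyldimethylsilyloxy)-7,11,11-trimethylspiro[5.5]undeca-1,4,7-trien-3-one | CC1=CC[C@H](O[Si](C)(C)C(C)(C)C)C(C)(C)C12C=CC(=O)C=C2 | intermediate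
15 | diethoxy(methyl)silyl dienol ether of 16, C1=C2–C3(OSi)=C4 (not isolated) | CC1=CC[C@H](O[Si](C)(C)C(C)(C)C)C(C)(C)[C@]12CC=C(O[Si](C)(OCC)OCC)C=C2 | intermediate
16 | (6S,10S)-10-(tert-butyldimethylsilyloxy)-7,11,11-trimethylspiro[5.5]undeca-1,7-dien-3-one | CC1=CC[C@H](O[Si](C)(C)C(C)(C)C)C(C)(C)[C@]12CCC(=O)C=C2 | intermediate
17 | lithium C2=C3 enolate of the ring-B ketone (not isolated) | CC1=CC[C@H](O[Si](C)(C)C(C)(C)C)C(C)(C)[C@]12CCC(O[Li])=CC2 | intermediate
18 | (6S,10S)-10-(tert-butyldimethylsilyloxy)-7,11,11-trimethylspiro[5.5]undeca-2,7-dien-3-yl trifluoromethanesulfonate | CC1=CC[C@H](O[Si](C)(C)C(C)(C)C)C(C)(C)[C@]12CCC(OS(=O)(=O)C(F)(F)F)=CC2 | intermediate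
19 | tert-butyldimethyl{[(6S,10S)-3,7,11,11-tetramethylspiro[5.5]undeca-2,7-dien-10-yl]oxy}silane | CC1=CC[C@H](O[Si](C)(C)C(C)(C)C)C(C)(C)[C@]12CCC(C)=CC2 | intermediate
20 | (6S,10S)-3,7,11,11-tetramethylspiro[5.5]undeca-2,7-dien-10-ol | CC1=CC[C@H](O)C(C)(C)[C@]12CCC(C)=CC2 | intermediate
21 | trioctyl(alkoxy)phosphonium bromide of 20 (not isolated) | CC1=CC[C@H](O[P+](CCCCCCCC)(CCCCCCCC)CCCCCCCC)C(C)(C)[C@]12CCC(C)=CC2.[Br-] | intermediate
22 | (6S,10R)-10-bromo-3,7,11,11-tetramethylspiro[5.5]undeca-2,7-diene | CC1=CC[C@@H](Br)C(C)(C)[C@]12CCC(C)=CC2 | intermediate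
23 | (2S,3R,6S,10R)-10-bromo-2,3-epoxy-3,7,11,11-tetramethylspiro[5.5]undec-7-ene | CC1=CC[C@@H](Br)C(C)(C)[C@]12CC[C@@]3(C)O[C@H]3C2 | intermediate
24 | (2S,3S,6S,10R)-3,10-dibromo-3,7,11,11-tetramethylspiro[5.5]undec-7-en-2-ol | CC1=CC[C@@H](Br)C(C)(C)[C@]12CC[C@](C)(Br)[C@@H](O)C2 | intermediate
25 | O-alkyl N,N-dimethylisobutyrimidate chloride of 24 (not isolated) | CC1=CC[C@@H](Br)C(C)(C)[C@]12CC[C@](C)(Br)[C@@H](OC(C(C)C)=[N+](C)C)C2.[Cl-] | intermediate
26 | C2–C3 bromonium chloride on the C7 face (not isolated) | CC1=CC[C@@H](Br)C(C)(C)[C@]12CC[C@]3(C)[Br+][C@@H]3C2.[Cl-] | intermediate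
27 | (2S,3S,6S,10R)-3,10-dibromo-2-chloro-3,7,11,11-tetramethylspiro[5.5]undec-7-ene | CC1=CC[C@@H](Br)C(C)(C)[C@]12CC[C@](C)(Br)[C@@H](Cl)C2 | target

**Step count and risks**

Total: 16 steps. Longest linear sequence: 16 steps (from 1; the route is fully linear).

Three steps most likely to fail:

1. Step 16. Chloride may re-enter the bromonium ion at the tertiary carbon C3 and the tertiary chloride so formed may not return to the ion, or the ion may lose a proton to give allylic halides. Fallback, from 22 back to 27: chlorine is brought in as the electrophile instead. Trichloroisocyanuric acid in aqueous acetone at 0 °C should add Cl and OH anti across C2=C3 (chloronium on the C11 face, water at the tertiary C3) to give the chlorohydrin (2S,3S,6S,10R)-10-bromo-2-chloro-3,7,11,11-tetramethylspiro[5.5]undec-7-en-3-ol F1. Bromotrimethylsilane in CH2Cl2 at −78 → −20 °C then exchanges the tertiary hydroxyl for bromide by an SN1 path in which the adjacent C–Cl bond is expected to shield its own face, giving 27. The weak point of this fallback is that an open tertiary cation could also take up bromide from the wrong face.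

2. Step 13. Backside attack at the neopentyl C10 is slow, so E2 elimination to the C9=C10 diene or ionisation with methyl migration from C11 may overtake the substitution. Fallback, from 20 back to 22: the C–Br bond is made by a radical, which neither rearranges nor needs a backside trajectory. Alcohol 20 is acylated with methyl chlorooxoacetate (Et3N, DMAP) to methyl (6S,10S)-3,7,11,11-tetramethylspiro[5.5]undeca-2,7-dien-10-yl oxalate F2, and this is hydrolysed with CsOH to caesium (6S,10S)-3,7,11,11-tetramethylspiro[5.5]undeca-2,7-dien-10-yl oxalate F3. Visible-light photoredox oxidation (iridium photocatalyst, blue light) in the presence of a bromine-atom donor such as CBrCl3 should expel two CO2 and give the C10 radical, which takes up bromine from the equatorial side, the axial side being screened by C5 of ring B, to give 22. This radical deoxyhalogenation of oxalates is established for hindered alkyl chlorides; the bromide variant and its facial preference would have to be checked, the C10 epimers being separable.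

3. Step 8. Ring closure may take place at C8 (5-exo-dig) to give a spiro[4.5] isomer, or the dienone may rearrange under the Lewis-acidic conditions by C–C migration to a rearomatised phenol. Fallback, from 10 back to 14: the alkyne is polarised so that only C7 can be attacked. Alkyne 10 is deprotonated (n-BuLi), oxidised with lithium tert-butyl peroxide and silylated (TIPSOTf) to the siloxyalkyne tert-butyl{4-[(3S)-3-(tert-butyldimethylsilyloxy)-2-methyl-6-(triisopropylsilyloxy)hex-5-yn-2-yl]phenoxy}dimethylsilane F4. Protonation at C8 with HNTf2 (1 equiv, CH2Cl2, −78 °C) gives a silyl ketenium ion whose central carbon C7 is attacked by the para carbon of the aryl silyl ether with loss of the aryl silyl group, giving (10S)-10-(tert-butyldimethylsilyloxy)-11,11-dimethyl-7-(triisopropylsilyloxy)spiro[5.5]undeca-1,4,7-trien-3-one F5. CsF and PhNTf2 convert the silyl enol ether into (10S)-10-(tert-butyldimethylsilyloxy)-11,11-dimethyl-3-oxospiro[5.5]undeca-1,4,7-trien-7-yl trifluoromethanesulfonate F6, and Suzuki methylation (Pd(PPh3)4, trimethylboroxine, K2CO3) gives 14.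

**Further compounds**
F1 | step 16 | (2S,3S,6S,10R)-10-bromo-2-chloro-3,7,11,11-tetramethylspiro[5.5]undec-7-en-3-ol | CC1=CC[C@@H](Br)C(C)(C)[C@]12CC[C@](C)(O)[C@@H](Cl)C2
F2 | step 13 | methyl (6S,10S)-3,7,11,11-tetramethylspiro[5.5]undeca-2,7-dien-10-yl oxalate | CC1=CC[C@H](OC(=O)C(=O)OC)C(C)(C)[C@]12CCC(C)=CC2
F3 | step 13 | caesium (6S,10S)-3,7,11,11-tetramethylspiro[5.5]undeca-2,7-dien-10-yl oxalate | CC1=CC[C@H](OC(=O)C(=O)[O-])C(C)(C)[C@]12CCC(C)=CC2.[Cs+]
F4 | step 8 | tert-butyl{4-[(3S)-3-(tert-butyldimethylsilyloxy)-2-methyl-6-(triisopropylsilyloxy)hex-5-yn-2-yl]phenoxy}dimethylsilane | CC(C)[Si](OC#CC[C@H](O[Si](C)(C)C(C)(C)C)C(C)(C)c1ccc(O[Si](C)(C)C(C)(C)C)cc1)(C(C)C)C(C)C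
F5 | step 8 | (10S)-10-(tert-butyldimethylsilyloxy)-11,11-dimethyl-7-(triisopropylsilyloxy)spiro[5.5]undeca-1,4,7-trien-3-one | CC(C)[Si](OC1=CC[C@H](O[Si](C)(C)C(C)(C)C)C(C)(C)C12C=CC(=O)C=C2)(C(C)C)C(C)C
F6 | step 8 | (10S)-10-(tert-butyldimethylsilyloxy)-11,11-dimethyl-3-oxospiro[5.5]undeca-1,4,7-trien-7-yl trifluoromethanesulfonate | O=C1C=CC2(C=C1)C(OS(=O)(=O)C(F)(F)F)=CC[C@H](O[Si](C)(C)C(C)(C)C)C2(C)C
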